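**Remark.** Ring locants follow one fixed numbering throughout, also in names: C1 is the quaternary carbinol, C7 its exocyclic carbon, C2 and C5 the allylic benzoate carbons, C3=C4 the alkene, C6 the free secondary carbinol. In the gold step the proton that ends on C4 is assumed to come from water added to the acetone.

## The problem

Compound 13 is a cyclohexene in which four contiguous ring carbons (C5, C6, C1, C2) carry oxygen and the C3=C4 alkene lies between two allylic benzoates. C1 is quaternary and bears the benzoyloxymethyl arm C7. The hydroxyls at C1 and C6 and the benzoate at C2 sit on one face and the C5 benzoate on the other; the absolute configuration is (1S,2R,5R,6S). C6 can fix C2 if their two oxygens are tied into one ring, and the pair can then fix C1 through the face of a C1 ketone. C5 is best set together with C6 in one C–C bond-forming event, but the accessible relationship is cis, so C5 must be inverted. Three of the five oxygens are benzoates and two are free, so C2 has to be told apart from C6. The late intermediates are fragile: benzoates migrate to cis-neighbouring hydroxyls under base, and the doubly allylic ester pattern can ionise or eliminate towards an arene under acid or heat. The enabling feature is that C2–C1–C6 is a dihydroxyacetone unit whose cis C2 and C6 oxygens can share one acetonide. In ring terms this is a 2,2-dimethyl-1,3-dioxan-5-one bridged by C3=C4–C5, a 2,4-dioxabicyclo[3.3.1]nonenone, which can be closed between the dioxanone α-carbon C2 and an alkyne on the C6 side chain.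

## Retrosynthesis

**13 ⇒ 12 (C5–O, with inversion).** The C5 benzoate is cut with inversion, leaving the cis-5,6-diol 12. One aldol event delivers C5 and C6 cis, so one inversion is the cheapest correction, and C5 is the allylic, least hindered secondary carbinol. The inversion is placed last because the ring is then monocyclic and flexible. In the bridged intermediates the incoming benzoate would be syn-axial to C7, and before C7 is installed an axial C5 substituent would block the ketone face needed later. The forward reaction must activate C5–OH in the presence of C6–OH and the tertiary C1–OH and must go SN2, not SN2′.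

**12 ⇒ 11 ⇒ 10 (acyl C–O at C2 and C7; Si–O at C5).** The two benzoates are removed to give tetraol 10, which still carries the C5 silyl ether. The silyl ether does double duty: it keeps C5 for the later inversion and it shields the cis-neighbouring C6 hydroxyl. The forward acylation must follow the order C7 (primary) > C2 (allylic secondary) > C6 (between quaternary C1 and the silyloxy carbon), with the tertiary C1–OH inert.

**10 ⇒ 9 (acetonide).** The C2 and C6 oxygens are tied back into the bridging acetonide of 9. This turns the flexible tetraol into a rigid bicycle with defined faces and hides two of four hydroxyls. The forward step is mild acetal exchange that spares the silyl ether.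

**9 ⇒ 8 ⇒ 7 (C1–C7).** The hydroxymethyl arm is cut from C1, leading through silane 8 to the bridged ketone 7. Both α-carbons of 7 are bridgeheads, so the ketone cannot enolise and a hydroxymethyl anion equivalent should add cleanly. Carrying C7 earlier would make C1 quaternary before ring closure and remove the ketone on which the ring closure depends. The forward addition must come from the carbocycle face so that the C1 hydroxyl ends cis to O2 and O6.

**7 ⇒ 6 (C2–C3, ring closure).** The carbocycle is opened between C2 and C3, giving the monocyclic enol silane 6 with a terminal alkyne on the C6 side chain. The neighbouring cuts are worse. A C3=C4 metathesis would need a vinyl group on the dihydroxyacetone α-carbon, and cutting C1–C2 or C1–C6 would break the dihydroxyacetone unit that is bought intact. The precursor has one ring and one stereocentre fewer. The forward reaction must close in the 6-endo-dig sense through C2.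

**6 ⇒ 5 ⇒ 4 (O–Si of the enol ether; C–Si of the alkyne).** The enol ether is traced to ketone 4 and the terminal alkyne to its C-silyl form 5. The enol ether is made first and the alkyne unmasked second, so that the base-labile α-alkoxy-β-silyloxy ketone never meets methoxide. The forward enolisation must go to the C2 methylene, not to C6.

**4 ⇒ 3 ⇒ 1 + 2 (C5–C6, aldol).** The C5–C6 bond is cut to the symmetrical dioxanone 1 and the silyl ynal 2. Both fragments are commercial, and one enamine-catalysed aldol sets C6 and C5 in absolute terms. The forward reaction must be anti-selective and must add 1,2 to the ynal.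

## Roads not taken

**Alternative 1: dioxygenase dearomatisation.** The cut removes the C5 and C6 oxygens and the benzoyl groups and goes back to benzoic acid A1. In the forward key step, whole cells expressing benzoate 1,2-dioxygenase with the diol dehydrogenase blocked add dioxygen across the ipso and ortho carbons, giving the diene diol acid A2.

- Merits: A2 already holds C7, the quaternary C1 carbinol and C2, with the absolute configuration of 13 at both centres. Carboxyl reduction, benzoylation at C7 and C2, hydroxyl-directed epoxidation of C5=C6 and opening at allylic C5 by benzoate would finish in about five or six operations. The trans C5/C6 pattern and the C2/C6 differentiation come for free.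
- Weak points: A2 is not a catalogue chemical in useful quantity and needs fermentation with a blocked mutant strain. The cyclohexadiene re-aromatises readily by dehydration. The epoxidation must pick one of two conjugated alkenes and one face, and the vinyl epoxide can open 1,2 or 1,4.
- Comparison: this road is clearly shorter and its oxygen differentiation is better. The chosen plan sets against it that it starts from purchasable compounds only, needs no biotransformation, avoids arene-prone dienes, and fixes each stereocentre by a predictable structural element.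

**Alternative 2: desymmetrising epoxidation of a para-quinol, then Wharton transposition.** The cut goes back to the achiral para-quinol A3. In the forward key step a chiral amine salt and H2O2 epoxidise one of the two enantiotopic enone arms on the face of the C1 hydroxyl, giving the syn-epoxy quinol A4. Wharton transposition would then give the diene diol monobenzoate A5, which needs the same late epoxidation and opening as Alternative 1.

- Merits: potentially the shortest fully chemical route (about seven steps from a phenol), and C1 and C2 are set in one operation.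
- Weak points: the key step asks for two selectivities at once (which arm, which face) on a cross-conjugated dienone with a quaternary γ-carbon. That substrate class is poorly activated as an iminium ion and has thin precedent for high enantiocontrol. Hydrazine in the Wharton step threatens the C7 benzoate, and A5 shares the aromatisation and regiochemistry problems of the diene route.
- Comparison: on step count this road wins. The chosen plan rests its absolute configuration on the much better established amino-acid-catalysed aldol of the dioxanone and has no intermediate that can collapse to an arene.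

**Alternative 3: Ferrier carbocyclisation of a galactose enopyranoside.** The cut opens the ring at C3–C4 and goes back to the 6-deoxyhex-5-enopyranoside A6. In the forward key step, hydroxymercuration (a mercury salt, divalent mercury) unmasks a keto-aldehyde whose enolate closes the ring, giving the β-hydroxycyclohexanone A7.

- Merits: the ring closure is reliable. The C5/C6 trans relationship comes from the sugar, so no inversion is needed, and C5–O (PMB) is differentiated from C6–O and C1–O (acetonide) from the start. That is better than the chosen plan, which has to invert C5 and to tell C2 from C6 by selective acylation.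
- Weak points: the ring must be mapped sugar C4 → C1, C5 → C2, C6 → C3, C1 → C4, C2 → C5, C3 → C6, because only then is C1 next to the ketone. With that mapping the surviving centres C5 and C6 of A7 (D-galacto series) are the mirror image of those in 13, so the dearer L-galacto series would be required. The sugar needs about six protecting-group and elimination steps before the key step. Afterwards dehydration, C7 introduction at C1 through an α-alkoxy enolate prone to β-elimination of the C6 oxygen, ketone reduction and protecting-group exchange bring the total well beyond fourteen steps. A mercury reagent is also needed.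
- Comparison: the chosen plan is shorter (eleven steps), builds the quaternary centre by addition to a non-enolisable ketone, and takes its chirality from an inexpensive catalyst.

Key step: step 5

## Route

**Step 1**
Reactants: 1 2,2-dimethyl-1,3-dioxan-5-one; 2 3-(trimethylsilyl)prop-2-ynal
Product: 3 (4S)-4-[(1S)-1-hydroxy-3-(trimethylsilyl)prop-2-yn-1-yl]-2,2-dimethyl-1,3-dioxan-5-one
Conditions: L-proline (30 mol %), DMF, 4 °C
Reagents that add atoms: none
Why: Proline-catalysed direct aldol reaction; the ring enamine of 1 is necessarily E and adds to the aldehyde face held by hydrogen bonding to the carboxylic acid, which should give the anti (4S,1′S) adduct and so set C6 and C5; the C-silyl group blocks conjugate addition of the catalyst to the ynal.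

**Step 2**
Reactants: 3 (4S)-4-[(1S)-1-hydroxy-3-(trimethylsilyl)prop-2-yn-1-yl]-2,2-dimethyl-1,3-dioxan-5-one
Product: 4 (4S)-4-[(1S)-1-[(tert-butyldimethylsilyl)oxy]-3-(trimethylsilyl)prop-2-yn-1-yl]-2,2-dimethyl-1,3-dioxan-5-one
Conditions: TBSOTf, 2,6-lutidine, CH2Cl2, −78 °C
Reagents that add atoms: tert-butyldimethylsilyl trifluoromethanesulfonate, CC(C)(C)[Si](C)(C)OS(=O)(=O)C(F)(F)F
Why: O-Silylation of the β-hydroxy ketone with a silyl triflate and a hindered pyridine base at low temperature outruns retro-aldol and enolisation, so no stereocentre is touched.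

**Step 3**
Reactants: 4 (4S)-4-[(1S)-1-[(tert-butyldimethylsilyl)oxy]-3-(trimethylsilyl)prop-2-yn-1-yl]-2,2-dimethyl-1,3-dioxan-5-one
Product: 5 (4S)-4-[(1S)-1-[(tert-butyldimethylsilyl)oxy]-3-(trimethylsilyl)prop-2-yn-1-yl]-2,2-dimethyl-5-[(triisopropylsilyl)oxy]-4H-1,3-dioxine
Conditions: TIPSOTf, Et3N, CH2Cl2, 0 °C to rt
Reagents that add atoms: triisopropylsilyl trifluoromethanesulfonate, CC(C)[Si](OS(=O)(=O)C(F)(F)F)(C(C)C)C(C)C
Why: Soft enolisation (silyl triflate and tertiary amine); the O-silylated ketone should lose a proton from the open C2 methylene, because the tetrasubstituted isomer would press the siloxy group against the branched C6 substituent; no enolate is formed, so C6 cannot epimerise and the β-silyloxy group cannot be eliminated.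

**Step 4**
Reactants: 5 (4S)-4-[(1S)-1-[(tert-butyldimethylsilyl)oxy]-3-(trimethylsilyl)prop-2-yn-1-yl]-2,2-dimethyl-5-[(triisopropylsilyl)oxy]-4H-1,3-dioxine
Product: 6 (4S)-4-[(1S)-1-[(tert-butyldimethylsilyl)oxy]prop-2-yn-1-yl]-2,2-dimethyl-5-[(triisopropylsilyl)oxy]-4H-1,3-dioxine
Conditions: K2CO3 (0.3 equiv), MeOH, 0 °C
Reagents that add atoms: none
Why: Methanolysis of the C(sp)–SiMe3 bond by catalytic methoxide; the hindered triisopropylsilyl enol ether and the secondary silyl ether should be inert, and with the ketone masked the base-labile C6 centre is safe.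

**Step 5**
Reactants: 6 (4S)-4-[(1S)-1-[(tert-butyldimethylsilyl)oxy]prop-2-yn-1-yl]-2,2-dimethyl-5-[(triisopropylsilyl)oxy]-4H-1,3-dioxine
Product: 7 (1S,5R,8S)-8-[(tert-butyldimethylsilyl)oxy]-3,3-dimethyl-2,4-dioxabicyclo[3.3.1]non-6-en-9-one
Conditions: [(tBu2(2-biphenylyl)P)Au(NCMe)]SbF6 (5 mol %, monovalent gold), acetone, H2O (2 equiv), rt
Reagents that add atoms: none
Why: The cationic phosphine–gold complex binds the terminal alkyne, the enol ether carbon C2 attacks the terminal carbon C3 anti to gold, water removes the silyl group from the resulting C1 siloxycarbenium ion, and protodeauration of the C4 vinylgold leaves the C3=C4 alkene and frees the catalyst. The closest known reaction type is the gold-catalysed carbocyclisation of cyclic silyl enol ethers onto pendant terminal alkynes, which gives bicyclo[3.3.1]nonenones. The carbocycle closes 6-endo-dig (C2, C1, C6, C5, C4, C3, both alkyne carbons in the ring), and the existing dioxane becomes the second ring of the bicycle. The one new stereocentre, C2, is dictated by C6, because the three-carbon bridge can span the dioxanone only on the face that carries the side chain, so O2 and O6 end cis. The step needs 6-endo over 5-exo closure and attack through C2, not C1. The terminal alkyne and the bulky biarylphosphine ligand favour attack at the unsubstituted terminus, and the propargylic silyloxy group at C5 disfavours positive charge at C4. The siloxy group on C1 makes the tertiary C1 oxocarbenium ion the better cation, so C2 is the nucleophilic carbon. Acetone as solvent and the non-nucleophilic counter-ion should keep the acetonide and the secondary silyl ether intact.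

**Step 6**
Reactants: 7 (1S,5R,8S)-8-[(tert-butyldimethylsilyl)oxy]-3,3-dimethyl-2,4-dioxabicyclo[3.3.1]non-6-en-9-one
Product: 8 (1S,5R,8S,9R)-8-[(tert-butyldimethylsilyl)oxy]-9-{[dimethyl(propan-2-yloxy)silyl]methyl}-3,3-dimethyl-2,4-dioxabicyclo[3.3.1]non-6-en-9-ol
Conditions: iPrOMe2SiCH2MgCl, THF, −78 to 0 °C; aq NH4Cl
Reagents that add atoms: (isopropoxydimethylsilyl)methylmagnesium chloride, CC(C)O[Si](C)(C)C[Mg]Cl
Why: Grignard 1,2-addition of a hydroxymethyl anion equivalent to a ketone that cannot enolise (both α-carbons are bridgeheads); the carbon should enter from the carbocycle face, anti to both α C–O bonds (polar Felkin–Anh) and away from the acetal methyl group over the dioxane face, so the C1 hydroxyl ends cis to O2 and O6.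

**Step 7**
Reactants: 8 (1S,5R,8S,9R)-8-[(tert-butyldimethylsilyl)oxy]-9-{[dimethyl(propan-2-yloxy)silyl]methyl}-3,3-dimethyl-2,4-dioxabicyclo[3.3.1]non-6-en-9-ol
Product: 9 (1S,5R,8S,9R)-8-[(tert-butyldimethylsilyl)oxy]-9-(hydroxymethyl)-3,3-dimethyl-2,4-dioxabicyclo[3.3.1]non-6-en-9-ol
Conditions: 30% H2O2, KF, KHCO3, THF/MeOH (1:1), rt
Reagents that add atoms: hydrogen peroxide, OO
Why: Tamao–Fleming oxidation of the alkoxysilane C–Si bond to C–OH; the buffered fluoride/peroxide medium avoids Peterson elimination of the β-hydroxysilane and should leave the alkene and the silyl ether alone.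

**Step 8**
Reactants: 9 (1S,5R,8S,9R)-8-[(tert-butyldimethylsilyl)oxy]-9-(hydroxymethyl)-3,3-dimethyl-2,4-dioxabicyclo[3.3.1]non-6-en-9-ol
Product: 10 (1R,2R,5S,6S)-5-[(tert-butyldimethylsilyl)oxy]-1-(hydroxymethyl)cyclohex-3-ene-1,2,6-triol
Conditions: PPTS (0.2 equiv), MeOH, rt
Reagents that add atoms: none
Why: Acid-catalysed transacetalisation to methanol; the bridging acetonide is strained (diaxial fusion, acetal methyl over the ring) and should leave well before the secondary silyl ether is touched.

**Step 9**
Reactants: 10 (1R,2R,5S,6S)-5-[(tert-butyldimethylsilyl)oxy]-1-(hydroxymethyl)cyclohex-3-ene-1,2,6-triol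
Product: 11 [(1S,2R,5S,6S)-2-(benzoyloxy)-5-[(tert-butyldimethylsilyl)oxy]-1,6-dihydroxycyclohex-3-en-1-yl]methyl benzoate
Conditions: BzCl (2.2 equiv), pyridine, CH2Cl2, −30 to 0 °C
Reagents that add atoms: benzoyl chloride, O=C(Cl)c1ccccc1
Why: Site-selective acylation without an acyl-transfer catalyst; the expected order is primary C7, then allylic C2, while C6–OH is screened by quaternary C1 and the cis silyloxy group on C5 and the tertiary C1–OH is inert; no stereocentre changes.

**Step 10**
Reactants: 11 [(1S,2R,5S,6S)-2-(benzoyloxy)-5-[(tert-butyldimethylsilyl)oxy]-1,6-dihydroxycyclohex-3-en-1-yl]methyl benzoate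
Product: 12 [(1S,2R,5S,6S)-2-(benzoyloxy)-1,5,6-trihydroxycyclohex-3-en-1-yl]methyl benzoate
Conditions: HF·pyridine, THF/pyridine, 0 °C to rt
Reagents that add atoms: none
Why: Fluoride cleavage of the Si–O bond in a buffered, slightly acidic medium, chosen because base-promoted benzoate migration to the cis hydroxyls is the main hazard here.

**Step 11**
Reactants: 12 [(1S,2R,5S,6S)-2-(benzoyloxy)-1,5,6-trihydroxycyclohex-3-en-1-yl]methyl benzoate
Product: 13 [(1S,2R,5R,6S)-2,5-bis(benzoyloxy)-1,6-dihydroxycyclohex-3-en-1-yl]methyl benzoate
Conditions: PPh3, DIAD, PhCO2H, THF, 0 °C to rt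
Reagents that add atoms: benzoic acid, O=C(O)c1ccccc1
Why: Mitsunobu reaction; the oxyphosphonium ion should form at the allylic, least hindered secondary hydroxyl and be displaced by benzoate with inversion, setting C5 as R; C6–OH is neopentyl-like, the C1–OH is tertiary, and the cis-5,6-diol cannot close to an epoxide.

## Compound list

1 | 2,2-dimethyl-1,3-dioxan-5-one | CC1(C)OCC(=O)CO1 | starting material
2 | 3-(trimethylsilyl)prop-2-ynal | C[Si](C)(C)C#CC=O | starting material
3 | (4S)-4-[(1S)-1-hydroxy-3-(trimethylsilyl)prop-2-yn-1-yl]-2,2-dimethyl-1,3-dioxan-5-one | C[Si](C)(C)C#C[C@H](O)[C@@H]1OC(C)(C)OCC1=O | intermediate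
4 | (4S)-4-[(1S)-1-[(tert-butyldimethylsilyl)oxy]-3-(trimethylsilyl)prop-2-yn-1-yl]-2,2-dimethyl-1,3-dioxan-5-one | C[Si](C)(C)C#C[C@H](O[Si](C)(C)C(C)(C)C)[C@@H]1OC(C)(C)OCC1=O | intermediate
5 | (4S)-4-[(1S)-1-[(tert-butyldimethylsilyl)oxy]-3-(trimethylsilyl)prop-2-yn-1-yl]-2,2-dimethyl-5-[(triisopropylsilyl)oxy]-4H-1,3-dioxine | C[Si](C)(C)C#C[C@H](O[Si](C)(C)C(C)(C)C)[C@@H]1OC(C)(C)OC=C1O[Si](C(C)C)(C(C)C)C(C)C | intermediate
6 | (4S)-4-[(1S)-1-[(tert-butyldimethylsilyl)oxy]prop-2-yn-1-yl]-2,2-dimethyl-5-[(triisopropylsilyl)oxy]-4H-1,3-dioxine | C#C[C@H](O[Si](C)(C)C(C)(C)C)[C@@H]1OC(C)(C)OC=C1O[Si](C(C)C)(C(C)C)C(C)C | intermediate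
7 | (1S,5R,8S)-8-[(tert-butyldimethylsilyl)oxy]-3,3-dimethyl-2,4-dioxabicyclo[3.3.1]non-6-en-9-one | O=C1[C@H]2C=C[C@H](O[Si](C)(C)C(C)(C)C)[C@@H]1OC(C)(C)O2 | intermediate
8 | (1S,5R,8S,9R)-8-[(tert-butyldimethylsilyl)oxy]-9-{[dimethyl(propan-2-yloxy)silyl]methyl}-3,3-dimethyl-2,4-dioxabicyclo[3.3.1]non-6-en-9-ol | CC(C)O[Si](C)(C)C[C@@]1(O)[C@H]2C=C[C@H](O[Si](C)(C)C(C)(C)C)[C@@H]1OC(C)(C)O2 | intermediate
9 | (1S,5R,8S,9R)-8-[(tert-butyldimethylsilyl)oxy]-9-(hydroxymethyl)-3,3-dimethyl-2,4-dioxabicyclo[3.3.1]non-6-en-9-ol | OC[C@@]1(O)[C@H]2C=C[C@H](O[Si](C)(C)C(C)(C)C)[C@@H]1OC(C)(C)O2 | intermediate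
10 | (1R,2R,5S,6S)-5-[(tert-butyldimethylsilyl)oxy]-1-(hydroxymethyl)cyclohex-3-ene-1,2,6-triol | OC[C@@]1(O)[C@H](O)C=C[C@H](O[Si](C)(C)C(C)(C)C)[C@@H]1O | intermediate
11 | [(1S,2R,5S,6S)-2-(benzoyloxy)-5-[(tert-butyldimethylsilyl)oxy]-1,6-dihydroxycyclohex-3-en-1-yl]methyl benzoate | O=C(OC[C@@]1(O)[C@H](OC(=O)c2ccccc2)C=C[C@H](O[Si](C)(C)C(C)(C)C)[C@@H]1O)c1ccccc1 | intermediate
12 | [(1S,2R,5S,6S)-2-(benzoyloxy)-1,5,6-trihydroxycyclohex-3-en-1-yl]methyl benzoate | O=C(OC[C@@]1(O)[C@H](OC(=O)c2ccccc2)C=C[C@H](O)[C@@H]1O)c1ccccc1 | intermediate
13 | [(1S,2R,5R,6S)-2,5-bis(benzoyloxy)-1,6-dihydroxycyclohex-3-en-1-yl]methyl benzoate | O=C(OC[C@@]1(O)[C@H](OC(=O)c2ccccc2)C=C[C@@H](OC(=O)c2ccccc2)[C@@H]1O)c1ccccc1 | target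

## Step count and risks

Total: 11 steps. Longest linear sequence: 11 steps (the route is linear from 1 and 2).

**Step 5 (key step).** The most likely failure is closure through the internal alkyne carbon (5-exo-dig). The second is simple hydrolysis of the enol ether before C–C bond formation. Both are plausible because the enol carbon is flanked by an acetal oxygen and the reactive conformer holds the side chain pseudoaxial against an acetal methyl group. The fallback forms the same C2–C3 bond by enolate alkenylation, sets out from 4 and rejoins at 7. Iododesilylation of 4 (N-iodosuccinimide, catalytic AgNO3, acetone) would give (4S)-4-[(1S)-1-[(tert-butyldimethylsilyl)oxy]-3-iodoprop-2-yn-1-yl]-2,2-dimethyl-1,3-dioxan-5-one F1. Diimide reduction (dipotassium azodicarboxylate, AcOH) would give the (Z)-vinyl iodide (4S)-4-[(1S,2Z)-1-[(tert-butyldimethylsilyl)oxy]-3-iodoprop-2-en-1-yl]-2,2-dimethyl-1,3-dioxan-5-one F2. Intramolecular ketone α-alkenylation with Pd(PPh3)4 (zerovalent palladium) and PhOK in THF would then close the ring to 7. Only the C2 enolate can reach the vinyl palladium, and the bridge again forces O2 cis to O6.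

**Step 3.** The likely failure is loss of regiocontrol by equilibration through the ammonium triflate, which would give the enol ether towards C6 and erase that stereocentre. The fallback uses the aldolate as a directing group, sets out from 3 and rejoins at 7. Two equivalents of LDA (THF, −78 °C) would form the alkoxide and then the enolate on the methylene side, since a second negative charge next to the alkoxide is disfavoured and oxide cannot be eliminated. TBSOTf would silylate both oxygens to give (4S)-4-[(1S)-1-[(tert-butyldimethylsilyl)oxy]-3-(trimethylsilyl)prop-2-yn-1-yl]-5-[(tert-butyldimethylsilyl)oxy]-2,2-dimethyl-4H-1,3-dioxine F3. Brief K2CO3/MeOH would give the terminal alkyne (4S)-4-[(1S)-1-[(tert-butyldimethylsilyl)oxy]prop-2-yn-1-yl]-5-[(tert-butyldimethylsilyl)oxy]-2,2-dimethyl-4H-1,3-dioxine F4, and the gold conditions of step 5 would convert F4 into 7.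

**Step 6.** The likely failure is poor facial selectivity: magnesium held by the two acetal oxygens could deliver the carbon from the dioxane face. The fallback uses a methylene donor without a Lewis-acidic metal, sets out from 7 and rejoins at 9. Dimethylsulfonium methylide (Me3SI, KHMDS, THF, −10 °C) would give the spiro-epoxide 8-[(tert-butyldimethylsilyl)oxy]-3,3-dimethylspiro[2,4-dioxabicyclo[3.3.1]non-6-ene-9,2′-oxirane] F5, with the oxygen on the dioxane side. CsOAc in DMF at 80 °C would open it at the methylene carbon to the C7 acetate F6, [8-[(tert-butyldimethylsilyl)oxy]-9-hydroxy-3,3-dimethyl-2,4-dioxabicyclo[3.3.1]non-6-en-9-yl]methyl acetate. K2CO3/MeOH would then give 9.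

**Step 9.** The likely failure is competing acylation at C6 or over-acylation, because the discrimination between the two secondary hydroxyls rests on sterics alone. The fallback masks C6–OH covalently, sets out from 9 and rejoins at 12.
- Benzoylation of the primary hydroxyl of 9 (BzCl, pyridine, 0 °C) would give [8-[(tert-butyldimethylsilyl)oxy]-9-hydroxy-3,3-dimethyl-2,4-dioxabicyclo[3.3.1]non-6-en-9-yl]methyl benzoate F7.
- HF·pyridine would free C5–OH to give (8,9-dihydroxy-3,3-dimethyl-2,4-dioxabicyclo[3.3.1]non-6-en-9-yl)methyl benzoate F8.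
- Catalytic camphorsulfonic acid in CH2Cl2 should let the strained bridging acetal migrate to the cis-5,6-diol, giving the cis-fused dioxolane (1,2-dihydroxy-5,6-O-isopropylidenecyclohex-3-en-1-yl)methyl benzoate F9. The position of the acetal would have to be confirmed before going on.
- C2–OH is then the only acylable hydroxyl, so BzCl/pyridine/DMAP would give the 2,7-dibenzoate 5,6-acetonide F10.
- Aqueous acetic acid at rt would give 12.

**Step 11.** The likely failures are SN2′ attack at C3, elimination towards a diene, or stalling of the activation as a cyclic phosphorane of the cis-5,6-diol. The fallback separates activation from displacement, sets out from 12 and rejoins at 13. Chloromethanesulfonyl chloride and pyridine at −20 °C should sulfonylate the allylic hydroxyl to give the C5 chloromethanesulfonate F11, [(1S,2R,5S,6S)-2-(benzoyloxy)-5-[(chloromethanesulfonyl)oxy]-1,6-dihydroxycyclohex-3-en-1-yl]methyl benzoate, used without purification. Caesium benzoate with 18-crown-6 in toluene would displace it with inversion to give 13.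

## Further compounds

F1 | step 5 | (4S)-4-[(1S)-1-[(tert-butyldimethylsilyl)oxy]-3-iodoprop-2-yn-1-yl]-2,2-dimethyl-1,3-dioxan-5-one | IC#C[C@H](O[Si](C)(C)C(C)(C)C)[C@@H]1OC(C)(C)OCC1=O
F2 | step 5 | (4S)-4-[(1S,2Z)-1-[(tert-butyldimethylsilyl)oxy]-3-iodoprop-2-en-1-yl]-2,2-dimethyl-1,3-dioxan-5-one | I/C=C\[C@H](O[Si](C)(C)C(C)(C)C)[C@@H]1OC(C)(C)OCC1=O
F3 | step 3 | (4S)-4-[(1S)-1-[(tert-butyldimethylsilyl)oxy]-3-(trimethylsilyl)prop-2-yn-1-yl]-5-[(tert-butyldimethylsilyl)oxy]-2,2-dimethyl-4H-1,3-dioxine | C[Si](C)(C)C#C[C@H](O[Si](C)(C)C(C)(C)C)[C@@H]1OC(C)(C)OC=C1O[Si](C)(C)C(C)(C)C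
F4 | step 3 | (4S)-4-[(1S)-1-[(tert-butyldimethylsilyl)oxy]prop-2-yn-1-yl]-5-[(tert-butyldimethylsilyl)oxy]-2,2-dimethyl-4H-1,3-dioxine | C#C[C@H](O[Si](C)(C)C(C)(C)C)[C@@H]1OC(C)(C)OC=C1O[Si](C)(C)C(C)(C)C
F5 | step 6 | 8-[(tert-butyldimethylsilyl)oxy]-3,3-dimethylspiro[2,4-dioxabicyclo[3.3.1]non-6-ene-9,2′-oxirane], epoxide oxygen on the dioxane side | O1C[C@]12[C@H]3C=C[C@H](O[Si](C)(C)C(C)(C)C)[C@@H]2OC(C)(C)O3
F6 | step 6 | [8-[(tert-butyldimethylsilyl)oxy]-9-hydroxy-3,3-dimethyl-2,4-dioxabicyclo[3.3.1]non-6-en-9-yl]methyl acetate (C7 acetate of 9) | CC(=O)OC[C@@]1(O)[C@H]2C=C[C@H](O[Si](C)(C)C(C)(C)C)[C@@H]1OC(C)(C)O2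
F7 | step 9 | [8-[(tert-butyldimethylsilyl)oxy]-9-hydroxy-3,3-dimethyl-2,4-dioxabicyclo[3.3.1]non-6-en-9-yl]methyl benzoate (C7 benzoate of 9) | O=C(OC[C@@]1(O)[C@H]2C=C[C@H](O[Si](C)(C)C(C)(C)C)[C@@H]1OC(C)(C)O2)c1ccccc1
F8 | step 9 | (8,9-dihydroxy-3,3-dimethyl-2,4-dioxabicyclo[3.3.1]non-6-en-9-yl)methyl benzoate (C5 hydroxyl free, cis to O6) | O=C(OC[C@@]1(O)[C@H]2C=C[C@H](O)[C@@H]1OC(C)(C)O2)c1ccccc1
F9 | step 9 | (1,2-dihydroxy-5,6-O-isopropylidenecyclohex-3-en-1-yl)methyl benzoate, all four ring oxygens cis | O=C(OC[C@@]1(O)[C@H](O)C=C[C@@H]2OC(C)(C)O[C@H]12)c1ccccc1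
F10 | step 9 | [2-(benzoyloxy)-1-hydroxy-5,6-O-isopropylidenecyclohex-3-en-1-yl]methyl benzoate, all four ring oxygens cis | O=C(OC[C@@]1(O)[C@H](OC(=O)c2ccccc2)C=C[C@@H]2OC(C)(C)O[C@H]12)c1ccccc1
F11 | step 11 | [(1S,2R,5S,6S)-2-(benzoyloxy)-5-[(chloromethanesulfonyl)oxy]-1,6-dihydroxycyclohex-3-en-1-yl]methyl benzoate | O=C(OC[C@@]1(O)[C@H](OC(=O)c2ccccc2)C=C[C@H](OS(=O)(=O)CCl)[C@@H]1O)c1ccccc1
A1 | alternative 1 | benzoic acid | O=C(O)c1ccccc1
A2 | alternative 1 | (1S,2R)-1,2-dihydroxycyclohexa-3,5-diene-1-carboxylic acid | O=C(O)[C@@]1(O)[C@H](O)C=CC=C1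
A3 | alternative 2 | (1-hydroxy-4-oxocyclohexa-2,5-dien-1-yl)methyl benzoate | O=C(OCC1(O)C=CC(=O)C=C1)c1ccccc1
A4 | alternative 2 | (2,3-epoxy-1-hydroxy-4-oxocyclohex-5-en-1-yl)methyl benzoate, epoxide cis to the C1 hydroxyl | O=C(OC[C@@]1(O)[C@@H]2O[C@@H]2C(=O)C=C1)c1ccccc1
A5 | alternative 2 | (1,2-dihydroxycyclohexa-3,5-dien-1-yl)methyl benzoate, hydroxyls cis | O=C(OC[C@@]1(O)[C@H](O)C=CC=C1)c1ccccc1
A6 | alternative 3 | methyl 6-deoxy-3,4-O-isopropylidene-2-O-(4-methoxybenzyl)-β-L-arabino-hex-5-enopyranoside (D-galacto series) | C=C1[C@@H]2OC(C)(C)O[C@@H]2[C@@H](OCc3ccc(OC)cc3)[C@@H](OC)O1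
A7 | alternative 3 | β-hydroxycyclohexanone from the Ferrier carbocyclisation, carrying the 3,4-O-isopropylidene and 2-O-(4-methoxybenzyl) groups (sugar numbering) | O=C1C[C@H](O)[C@H](OCc3ccc(OC)cc3)[C@H]2OC(C)(C)O[C@@H]12
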